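The two aryl–C(=O) bonds that tie the bridges to the diaryl ether core are disconnected, giving 2-methoxydiphenyl ether and two molecules of an O-protected (3-hydroxyphenyl)acetyl chloride. The design exploits that each bridge leaves the core para to an oxygen: C-5 of ring A lies para to the C-2 oxygen (methoxy, later the free OH) and meta to the bridging oxygen, and C-4' of ring B lies para to that bridging oxygen. One double Friedel–Crafts acylation therefore assembles the whole four-ring carbon skeleton; no ring is closed. The acid chloride carries its phenol as an acetate, so that terminal rings C and D cannot compete as nucleophiles.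

Key step: step 4

Ring labels: ring A is the trisubstituted ring of the diaryl ether (C-1 ether oxygen, C-2 OMe/OH, C-5 bridge); ring B is the para-disubstituted ring (C-1' ether oxygen, C-4' bridge); rings C and D are the terminal 3-oxygenated phenyl rings.

Remark on the chemistry: a methyl ether on rings C and D would leave their positions para to OMe at least as nucleophilic as the intended core positions, so the acylating agent could acylate itself and the product. The acetate, complexed by AlCl3, removes this competition, and every later step tolerates a phenol that is freed early. All compounds are achiral.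

Step 1
Reactants: 1 guaiacol (2-methoxyphenol); 2 bromobenzene
Product: 3 2-methoxydiphenyl ether (1-methoxy-2-phenoxybenzene)
Conditions: CuI (10 mol%), N,N-dimethylglycine·HCl (30 mol%), Cs2CO3 (2 equiv), 1,4-dioxane, 100 °C
Reagents that add atoms: none
Why: Ligand-accelerated Ullmann diaryl ether coupling, for which an unhindered aryl bromide and a phenol with only a small ortho methoxy group are standard partners.

Step 2
Reactants: 4 (3-hydroxyphenyl)acetic acid
Product: 5 (3-acetoxyphenyl)acetic acid
Conditions: Ac2O (1.5 equiv), aq. NaOH (2.2 equiv), 0 °C; then aq. HCl to pH 2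
Reagents that add atoms: acetic anhydride, CC(=O)OC(C)=O
Why: Schotten–Baumann-type O-acetylation of the phenoxide in cold aqueous base, in which any mixed anhydride formed at the carboxylate hydrolyses back to the acid, so only the phenol stays acylated.

Step 3
Reactants: 5 (3-acetoxyphenyl)acetic acid
Product: 6 (3-acetoxyphenyl)acetyl chloride
Conditions: (COCl)2 (1.3 equiv), DMF (cat.), CH2Cl2, 0 °C → rt; volatiles removed, used crude
Reagents that add atoms: oxalyl chloride, ClC(=O)C(Cl)=O
Why: Standard acid chloride formation through the DMF-derived chloroiminium catalyst, with only gaseous by-products and conditions to which the aryl acetate is inert.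

Step 4
Reactants: 3 2-methoxydiphenyl ether; 6 (3-acetoxyphenyl)acetyl chloride (2.3 equiv)
Product: 8 bis(deoxybenzoin) diacetate 2-(3-acetoxyphenyl)-1-[3-[4-[(3-acetoxyphenyl)acetyl]phenoxy]-4-methoxyphenyl]ethan-1-one, via ring A monoketone 7 (not isolated)
Conditions: AlCl3 (5 equiv), CH2Cl2, 0 °C → rt (6 and AlCl3 premixed, 3 added last); ice/aq. HCl
Reagents that add atoms: none
Why: AlCl3 ionises 6 to an arylacetyl acylium species that attacks C-5 of ring A and then C-4' of ring B in two intermolecular electrophilic aromatic substitutions, each cationic sigma complex being stabilised by the lone pair of the oxygen para to the point of attack. The closest known reaction type is the Friedel–Crafts acylation of alkoxyarenes with arylacetyl chlorides to deoxybenzoins, together with the 4,4'-diacylation of diphenyl ether. No ring is closed and no stereocentre is created. On ring A the methoxy group is a stronger para donor than the aryloxy group, so C-5 should be preferred over C-4 (para to the bridging oxygen but only meta to OMe); on ring B the bridging oxygen directs to C-4' and the bulky electrophile avoids the ortho positions. Because the first ketone is meta to the bridging oxygen and not conjugated with it, ring B keeps most of its reactivity, whereas each AlCl3-complexed ketone closes its own ring to further acylation. Rings C and D, bearing AlCl3-complexed acetoxy groups, are far less nucleophilic than either core ring, which confines the reaction to the core.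

Step 5
Reactants: 8 bis(deoxybenzoin) diacetate
Product: 9 3-[2-[4-[5-[2-(3-acetoxyphenyl)ethyl]-2-methoxyphenoxy]phenyl]ethyl]phenyl acetate
Conditions: Et3SiH (6 equiv), TFA, rt → 50 °C
Reagents that add atoms: none
Why: Ionic hydrogenation (Kursanov–Parnes reduction), in which each protonated aryl ketone takes hydride from silicon, the benzylic alcohol ionises to a cation stabilised by the para oxygen and a second hydride gives the methylene group, while acetates, the methyl ether and the diaryl ether are inert to TFA and silane.

Step 6
Reactants: 9 3-[2-[4-[5-[2-(3-acetoxyphenyl)ethyl]-2-methoxyphenoxy]phenyl]ethyl]phenyl acetate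
Product: 11 perrottetin E, via ring A phenol diacetate 10 (not isolated)
Conditions: BBr3 (4 equiv), CH2Cl2, −78 °C → rt; then MeOH, 50 °C
Reagents that add atoms: none
Why: Lewis acid cleavage of the aryl methyl ether (bromide attacks the methyl group of the BBr3–ether adduct) followed by methanolysis, in which the methanol quench frees the phenol from boron and generates HBr, and the acidic methanol removes both aryl acetates by transesterification; any acetate already cleaved by BBr3 converges on the same product.

Compound list
1 | guaiacol (2-methoxyphenol) | COc1ccccc1O | starting material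
2 | bromobenzene | Brc1ccccc1 | starting material
3 | 2-methoxydiphenyl ether (1-methoxy-2-phenoxybenzene) | COc1ccccc1Oc1ccccc1 | intermediate
4 | (3-hydroxyphenyl)acetic acid | OC(=O)Cc1cccc(O)c1 | starting material
5 | (3-acetoxyphenyl)acetic acid | CC(=O)Oc1cccc(CC(=O)O)c1 | intermediate
6 | (3-acetoxyphenyl)acetyl chloride | CC(=O)Oc1cccc(CC(=O)Cl)c1 | intermediate
7 | 2-(3-acetoxyphenyl)-1-(4-methoxy-3-phenoxyphenyl)ethan-1-one (monoketone, acylated on ring A only) | CC(=O)Oc1cccc(CC(=O)c2ccc(OC)c(Oc3ccccc3)c2)c1 | intermediate (not isolated)
8 | 2-(3-acetoxyphenyl)-1-[3-[4-[(3-acetoxyphenyl)acetyl]phenoxy]-4-methoxyphenyl]ethan-1-one (bis(deoxybenzoin) diacetate; acyl groups at C-5 of ring A and C-4' of ring B) | CC(=O)Oc1cccc(CC(=O)c2ccc(Oc3cc(C(=O)Cc4cccc(OC(C)=O)c4)ccc3OC)cc2)c1 | intermediate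
9 | 3-[2-[4-[5-[2-(3-acetoxyphenyl)ethyl]-2-methoxyphenoxy]phenyl]ethyl]phenyl acetate (perrottetin E ring A methyl ether, rings C and D acetylated) | CC(=O)Oc1cccc(CCc2ccc(Oc3cc(CCc4cccc(OC(C)=O)c4)ccc3OC)cc2)c1 | intermediate
10 | 3-[2-[4-[5-[2-(3-acetoxyphenyl)ethyl]-2-hydroxyphenoxy]phenyl]ethyl]phenyl acetate (ring A phenol free, rings C and D still acetylated) | CC(=O)Oc1cccc(CCc2ccc(Oc3cc(CCc4cccc(OC(C)=O)c4)ccc3O)cc2)c1 | intermediate (not isolated)
11 | perrottetin E, 4-[2-(3-hydroxyphenyl)ethyl]-2-[4-[2-(3-hydroxyphenyl)ethyl]phenoxy]phenol | Oc1cccc(CCc2ccc(Oc3cc(CCc4cccc(O)c4)ccc3O)cc2)c1 | target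

Total step count: 6. Longest linear sequence: 5 steps (steps 2 to 6, from 4).

Steps most likely to fail

1. Step 4. What may go wrong: loss of site selectivity on ring A (attack at C-4, para to the bridging oxygen, competing with C-5), a second acylation on ring B that stalls, or Fries-type acetyl transfer from the AlCl3-complexed aryl acetates if the mixture has to be forced. Fallback: the regiochemistry is fixed by halogens placed beforehand, and the ketones are made by cross-coupling instead of electrophilic substitution. The fallback sets out from acid chloride 6 and comes back to the route at bis(deoxybenzoin) 8. Commercial 5-bromo-2-methoxyphenol and 4-bromophenylboronic acid are joined by Chan–Lam coupling (Cu(OAc)2, pyridine, 4 Å sieves, air, CH2Cl2, rt) to 4-bromo-2-(4-bromophenoxy)-1-methoxybenzene F1. Double bromine–lithium exchange (n-BuLi, THF, −78 °C) should give the dilithiated diaryl ether F2, and ZnCl2 turns it into the bis(arylzinc chloride) F3. Negishi acylation of F3 with 6 (2.2 equiv, Pd(PPh3)4 cat., THF, 0 °C → rt), which tolerates the acetates, then delivers 8.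

2. Step 5. What may go wrong: incomplete deoxygenation at the less electron-rich ring B ketone, or capture of a benzylic cation by an electron-rich arene (Friedel–Crafts dimerisation) instead of by the silane. Fallback: heterogeneous hydrogenolysis replaces hydride transfer to a cation. It sets out from 8 and comes back at 9. Under H2 (4 bar), Pd/C, AcOH and HClO4 (cat.) at 50 °C, the two ketones are first hydrogenated to the bis(benzylic alcohol) F4 (mixture of diastereomers, not isolated). The acid-activated benzylic C–O bonds of F4 are then cleaved on the metal to give 9.

3. Step 6. What may go wrong: incomplete methanolysis of the acetates, or ring bromination and partial decomposition of the electron-rich product under the strong Lewis acid. Fallback: base and nucleophile replace the Lewis acid. It sets out from 9 and comes back at 11. K2CO3 in MeOH at rt removes both acetates to give the bisphenol methyl ether 4-[2-(3-hydroxyphenyl)ethyl]-2-[4-[2-(3-hydroxyphenyl)ethyl]phenoxy]anisole F5. Sodium ethanethiolate in DMF at 130 °C then cleaves the remaining methyl ether by SN2 attack at the methyl carbon, and acidification gives 11.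

Further compounds
F1 | step 4 | 4-bromo-2-(4-bromophenoxy)-1-methoxybenzene | COc1ccc(Br)cc1Oc1ccc(Br)cc1
F2 | step 4 | 4-lithio-2-(4-lithiophenoxy)-1-methoxybenzene (dilithiated diaryl ether) | COc1ccc([Li])cc1Oc1ccc([Li])cc1
F3 | step 4 | bis(arylzinc chloride) of 2-methoxydiphenyl ether, zinc at C-5 and C-4' | COc1ccc([Zn]Cl)cc1Oc1ccc([Zn]Cl)cc1
F4 | step 5 | bis(benzylic alcohol) from 8, 3-[2-[3-[4-[2-(3-acetoxyphenyl)-1-hydroxyethyl]phenoxy]-4-methoxyphenyl]-2-hydroxyethyl]phenyl acetate, mixture of diastereomers | CC(=O)Oc1cccc(CC(O)c2ccc(Oc3cc(C(O)Cc4cccc(OC(C)=O)c4)ccc3OC)cc2)c1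
F5 | step 6 | 4-[2-(3-hydroxyphenyl)ethyl]-2-[4-[2-(3-hydroxyphenyl)ethyl]phenoxy]anisole (perrottetin E ring A methyl ether) | COc1ccc(CCc2cccc(O)c2)cc1Oc1ccc(CCc2cccc(O)c2)cc1
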